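Ring A is taken apart completely. This pentasubstituted benzene, with the geranyl group on C6 between the oxygens on C5 and C7 and fused to ring C through C4a–C8a, is built last, on a ring C that already holds O1, the C4 ketone and the 2S aryl centre. Light-induced Wolff rearrangement of a pyranone-bound diazo ketone gives a vinylketene; a geranyl-bearing silyl ynol ether adds to it, and cyclobutenone opening followed by 6π closure forges C8–C8a, C5–C6, C7–C8 and C4a–C5 in one operation, so geranyl can only reach C6. The precursor is a (2S)-2-aryl-6-diazoacetyl-2,3-dihydropyran-4-one from a catalytic asymmetric aldol–cyclisation.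

Key step: step 8

Assumption: Ti(OiPr)4/(S)-BINOL is taken to deliver the dienol ether to the Si face of aldehyde 2, by analogy with related additions to aryl aldehydes, which gives 2S; if the first batch shows the opposite sense, (R)-BINOL is used with no other change.

Step 1
Reactants: 1 isovanillin (3-hydroxy-4-methoxybenzaldehyde)
Product: 2 4-methoxy-3-(triisopropylsilyloxy)benzaldehyde
Conditions: TIPSCl, imidazole, DMF, rt
Reagents that add atoms: triisopropylsilyl chloride, CC(C)[Si](Cl)(C(C)C)C(C)C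
Why: Silylation of a phenol with a silyl chloride and imidazole is routine, and the triisopropylsilyl ether shields the 3'-OH from ketenes in step 8 and leaves together with the 7-O-silyl group in step 9.

Step 2
Reactants: 3 methyl 2,4-dioxopentanoate
Product: 4 methyl (2Z)-2,4-bis(trimethylsilyloxy)penta-2,4-dienoate
Conditions: TMSOTf (2.2 equiv), Et3N (2.5 equiv), Et2O, 0 °C to rt; used directly
Reagents that add atoms: trimethylsilyl triflate, C[Si](C)(C)OS(=O)(=O)C(F)(F)F
Why: Double O-silylation by soft enolisation with a silyl triflate and an amine converts first the enolised 1,3-dicarbonyl unit and then the methyl ketone, whose CH3 is the only position left for the second enol ether, into the bis-silyl dienol ether.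

Step 3
Reactants: 2 4-methoxy-3-(triisopropylsilyloxy)benzaldehyde; 4 methyl (2Z)-2,4-bis(trimethylsilyloxy)penta-2,4-dienoate
Product: 6 methyl (2S)-2-[4-methoxy-3-(triisopropylsilyloxy)phenyl]-4-oxo-3,4-dihydro-2H-pyran-6-carboxylate, via aldol adduct 5 (not isolated)
Conditions: (S)-BINOL (20 mol%), Ti(OiPr)4 (10 mol%), 4 Å MS, Et2O, −20 °C; then TFA, CH2Cl2, 0 °C
Reagents that add atoms: none
Why: A vinylogous Mukaiyama aldol addition (formal hetero-Diels–Alder reaction) of the terminal CH2 of 4 to the aldehyde gives 5, and trifluoroacetic acid then closes the benzylic oxygen onto the silyloxy-acrylate carbon with loss of silanol to give the pyranone; the 2S centre is set in the aldol step by the Ti(OiPr)4/(S)-BINOL catalyst, which should expose the Si face of the aldehyde.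

Step 4
Reactants: 6 methyl (2S)-2-[4-methoxy-3-(triisopropylsilyloxy)phenyl]-4-oxo-3,4-dihydro-2H-pyran-6-carboxylate
Product: 8 (2S)-2-[4-methoxy-3-(triisopropylsilyloxy)phenyl]-4-oxo-3,4-dihydro-2H-pyran-6-carboxylic acid, via trimethylstannyl ester 7 (not isolated)
Conditions: Me3SnOH (3 equiv), ClCH2CH2Cl, 70 °C; then 0.5 M aq. HCl wash
Reagents that add atoms: trimethyltin hydroxide, C[Sn](C)(C)O
Why: Ester hydrolysis with Me3SnOH cleaves the activated methyl ester through its stannyl ester under nearly neutral conditions, which avoids the C3 enolate that would open ring C by β-elimination and erode the C2 configuration.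

Step 5
Reactants: 8 (2S)-2-[4-methoxy-3-(triisopropylsilyloxy)phenyl]-4-oxo-3,4-dihydro-2H-pyran-6-carboxylic acid
Product: 10 (2S)-6-(diazoacetyl)-2-[4-methoxy-3-(triisopropylsilyloxy)phenyl]-2,3-dihydro-4H-pyran-4-one, via acid chloride 9 (not isolated)
Conditions: (COCl)2, cat. DMF, CH2Cl2, 0 °C to rt, evaporate; then CH2N2 (3 equiv), Et2O, −20 to 0 °C
Reagents that add atoms: diazomethane, C=[N+]=[N-]
Why: Acylation of diazomethane by the acid chloride (first stage of an Arndt–Eistert sequence) is fast in the cold, whereas dipolar cycloaddition to C5=C6 is slowed by the donor oxygen on C6, and the excess diazomethane consumes the HCl that would otherwise turn the diazo ketone into a chloromethyl ketone.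

Step 6
Reactants: 11 geranyl bromide ((2E)-1-bromo-3,7-dimethylocta-2,6-diene)
Product: 12 (4E)-5,9-dimethyldeca-4,8-dien-1-yne
Conditions: HC≡CMgBr, CuCl (10 mol%), THF, 0 to 50 °C
Reagents that add atoms: ethynylmagnesium bromide, C#C[Mg]Br
Why: CuCl-catalysed coupling of HC≡CMgBr with the primary allylic bromide gives the skipped enyne by substitution at the unhindered CH2, which leaves the E-trisubstituted alkene untouched.

Step 7
Reactants: 12 (4E)-5,9-dimethyldeca-4,8-dien-1-yne
Product: 15 triisopropyl{[(4E)-5,9-dimethyldeca-4,8-dien-1-yn-1-yl]oxy}silane, via lithium acetylide 13 (not isolated), via lithium ynolate 14 (not isolated)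
Conditions: n-BuLi, THF, −78 °C; LiOOt-Bu (from t-BuOOH and LiN(SiMe3)2, THF, −78 °C), to 0 °C; TIPSOTf, −78 to 0 °C
Reagents that add atoms: tert-butyl hydroperoxide (as its lithium salt), CC(C)(C)OO; triisopropylsilyl triflate, CC(C)[Si](OS(=O)(=O)C(F)(F)F)(C(C)C)C(C)C
Why: Oxidation of a lithium acetylide by lithium tert-butyl peroxide (oxenoid oxygen transfer with loss of tert-butoxide) gives the lithium ynolate, which the bulky silyl triflate traps on oxygen as a purifiable triisopropylsilyl ynol ether, and only the alkyne terminus is lithiated because its C–H is far more acidic than the allylic-propargylic CH2.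

Step 8
Reactants: 10 (2S)-6-(diazoacetyl)-2-[4-methoxy-3-(triisopropylsilyloxy)phenyl]-2,3-dihydro-4H-pyran-4-one; 15 triisopropyl{[(4E)-5,9-dimethyldeca-4,8-dien-1-yn-1-yl]oxy}silane
Product: 20 (2S)-6-geranyl-5-hydroxy-4'-methoxy-7,3'-bis(triisopropylsilyloxy)flavanone, via vinylketene 16 (not isolated), via vinylcyclobutenone 17 (not isolated), via dienylketene 18 (not isolated), via cyclohexadienone 19 (not isolated)
Conditions: 15 (1.5 equiv), hν (LEDs, 420–450 nm), degassed toluene (0.02 M), 20 °C; then 80 °C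
Reagents that add atoms: none
Why: This is a Danheiser benzannulation of an α,β-unsaturated α'-diazo ketone with a siloxyalkyne: excitation of the diazo chromophore expels N2, and the Wolff shift of pyranone C6 onto the diazo carbon (bond C8–C8a) gives vinylketene 16, whose vinyl unit is the pyranone C5=C6 bond. The electron-rich ynol ether adds to the ketene C=C in a [2+2] cycloaddition, its geranyl-bearing carbon bonding to the ketene carbon (C5–C6) and its silyloxy carbon to the former diazo carbon (C7–C8), which gives cyclobutenone 17. On warming, reversible 4π electrocyclic opening of 17 gives dienylketene 18, and ring A closes by thermal 6π electrocyclisation of the ketene carbon onto pyranone C5 (C4a–C5); keto tautomer 19, whose C4a hydrogen lies between two carbonyl groups, enolises at once to the chelated 5-OH phenol. No stereocentre is created in the product (the ring carbon of 17 and C4a of 19 are transient), and C2 is a spectator because the medium contains neither acid nor base that could open ring C. The selectivity needed is regiochemical: the polarity of the ketene and ynol ether pair places geranyl next to the new hydroxyl, and because O1 is bonded to C8a from the start, no choice between C6 and C8 arises. Chemoselectivity rests on light that only the diazo ketone absorbs and on the far higher reactivity of the ynol ether towards ketenes compared with the trisubstituted geranyl alkenes.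

Step 9
Reactants: 20 (2S)-6-geranyl-5-hydroxy-4'-methoxy-7,3'-bis(triisopropylsilyloxy)flavanone
Product: 21 (2S)-6-geranyl-5,7,3'-trihydroxy-4'-methoxyflavanone (CNP0264411.1)
Conditions: TBAF, AcOH (1:1, 3 equiv), THF, 0 °C to rt
Reagents that add atoms: none
Why: Fluoride-induced desilylation removes both aryl silyl ethers, and the acetic acid buffer keeps the medium from becoming basic enough to open the flavanone to its chalcone, which would racemise C2.

Compound list
1 | isovanillin (3-hydroxy-4-methoxybenzaldehyde) | COc1ccc(C=O)cc1O | starting material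
2 | 4-methoxy-3-(triisopropylsilyloxy)benzaldehyde | COc1ccc(C=O)cc1O[Si](C(C)C)(C(C)C)C(C)C | intermediate
3 | methyl 2,4-dioxopentanoate | COC(=O)C(=O)CC(C)=O | starting material
4 | methyl (2Z)-2,4-bis(trimethylsilyloxy)penta-2,4-dienoate | COC(=O)/C(O[Si](C)(C)C)=C/C(=C)O[Si](C)(C)C | intermediate
5 | methyl (2Z,6S)-6-[4-methoxy-3-(triisopropylsilyloxy)phenyl]-4-oxo-2,6-bis(trimethylsilyloxy)hex-2-enoate (aldol adduct, not isolated) | COc1ccc([C@@H](O[Si](C)(C)C)CC(=O)/C=C(O[Si](C)(C)C)/C(=O)OC)cc1O[Si](C(C)C)(C(C)C)C(C)C | intermediate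
6 | methyl (2S)-2-[4-methoxy-3-(triisopropylsilyloxy)phenyl]-4-oxo-3,4-dihydro-2H-pyran-6-carboxylate | COc1ccc([C@@H]2CC(=O)C=C(O2)C(=O)OC)cc1O[Si](C(C)C)(C(C)C)C(C)C | intermediate
7 | trimethylstannyl (2S)-2-[4-methoxy-3-(triisopropylsilyloxy)phenyl]-4-oxo-3,4-dihydro-2H-pyran-6-carboxylate (not isolated) | COc1ccc([C@@H]2CC(=O)C=C(O2)C(=O)O[Sn](C)(C)C)cc1O[Si](C(C)C)(C(C)C)C(C)C | intermediate
8 | (2S)-2-[4-methoxy-3-(triisopropylsilyloxy)phenyl]-4-oxo-3,4-dihydro-2H-pyran-6-carboxylic acid | COc1ccc([C@@H]2CC(=O)C=C(O2)C(=O)O)cc1O[Si](C(C)C)(C(C)C)C(C)C | intermediate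
9 | (2S)-2-[4-methoxy-3-(triisopropylsilyloxy)phenyl]-4-oxo-3,4-dihydro-2H-pyran-6-carbonyl chloride (not isolated) | COc1ccc([C@@H]2CC(=O)C=C(O2)C(Cl)=O)cc1O[Si](C(C)C)(C(C)C)C(C)C | intermediate
10 | (2S)-6-(diazoacetyl)-2-[4-methoxy-3-(triisopropylsilyloxy)phenyl]-2,3-dihydro-4H-pyran-4-one | COc1ccc([C@@H]2CC(=O)C=C(O2)C(=O)C=[N+]=[N-])cc1O[Si](C(C)C)(C(C)C)C(C)C | intermediate
11 | geranyl bromide ((2E)-1-bromo-3,7-dimethylocta-2,6-diene) | CC(C)=CCC/C(C)=C/CBr | starting material
12 | (4E)-5,9-dimethyldeca-4,8-dien-1-yne | C#CC/C=C(\C)CCC=C(C)C | intermediate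
13 | lithium (4E)-5,9-dimethyldeca-4,8-dien-1-yn-1-ide (not isolated) | [Li+].[C-]#CC/C=C(\C)CCC=C(C)C | intermediate
14 | lithium (4E)-5,9-dimethyldeca-4,8-dien-1-yn-1-olate (not isolated) | [Li+].[O-]C#CC/C=C(\C)CCC=C(C)C | intermediate
15 | triisopropyl{[(4E)-5,9-dimethyldeca-4,8-dien-1-yn-1-yl]oxy}silane | CC(C)[Si](OC#CC/C=C(\C)CCC=C(C)C)(C(C)C)C(C)C | intermediate
16 | (2S)-2-[4-methoxy-3-(triisopropylsilyloxy)phenyl]-6-(2-oxoethenyl)-2,3-dihydro-4H-pyran-4-one (vinylketene, not isolated) | COc1ccc([C@@H]2CC(=O)C=C(O2)C=C=O)cc1O[Si](C(C)C)(C(C)C)C(C)C | intermediate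
17 | 2-geranyl-4-{(2S)-2-[4-methoxy-3-(triisopropylsilyloxy)phenyl]-4-oxo-3,4-dihydro-2H-pyran-6-yl}-3-(triisopropylsilyloxy)cyclobut-2-en-1-one, either configuration at the cyclobutenone C4 (not isolated) | COc1ccc([C@@H]2CC(=O)C=C(O2)C3C(=O)C(C/C=C(\C)CCC=C(C)C)=C3O[Si](C(C)C)(C(C)C)C(C)C)cc1O[Si](C(C)C)(C(C)C)C(C)C | intermediate
18 | (2S)-6-[(1E)-3-geranyl-4-oxo-2-(triisopropylsilyloxy)buta-1,3-dien-1-yl]-2-[4-methoxy-3-(triisopropylsilyloxy)phenyl]-2,3-dihydro-4H-pyran-4-one (dienylketene, not isolated) | COc1ccc([C@@H]2CC(=O)C=C(O2)/C=C(O[Si](C(C)C)(C(C)C)C(C)C)\C(C/C=C(\C)CCC=C(C)C)=C=O)cc1O[Si](C(C)C)(C(C)C)C(C)C | intermediate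
19 | (2S)-6-geranyl-2-[4-methoxy-3-(triisopropylsilyloxy)phenyl]-7-(triisopropylsilyloxy)-2,3-dihydro-4H-chromene-4,5(4aH)-dione, either configuration at C4a (keto tautomer, not isolated) | COc1ccc([C@@H]2CC(=O)C3C(=O)C(C/C=C(\C)CCC=C(C)C)=C(O[Si](C(C)C)(C(C)C)C(C)C)C=C3O2)cc1O[Si](C(C)C)(C(C)C)C(C)C | intermediate
20 | (2S)-6-geranyl-5-hydroxy-4'-methoxy-7,3'-bis(triisopropylsilyloxy)flavanone | COc1ccc([C@@H]2CC(=O)c3c(cc(O[Si](C(C)C)(C(C)C)C(C)C)c(C/C=C(\C)CCC=C(C)C)c3O)O2)cc1O[Si](C(C)C)(C(C)C)C(C)C | intermediate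
21 | (2S)-6-geranyl-5,7,3'-trihydroxy-4'-methoxyflavanone | COc1ccc([C@@H]2CC(=O)c3c(cc(O)c(C/C=C(\C)CCC=C(C)C)c3O)O2)cc1O | target

Total step count: 9.
Longest linear sequence: 6 steps (1 → 2 → 6 → 8 → 10 → 20 → 21; the ynol ether arm is 2 steps).

Steps most likely to fail

1. Step 8. After loss of N2 the excited diazo ketone may follow carbene pathways in place of the Wolff shift, the enone may undergo light-driven cycloaddition with the alkenes, the ketene may acylate the product phenol, or the sequence may stall before the 6π closure. The fallback drops the benzannulation and closes ring C last by chalcone chemistry; it sets out from isovanillin 1 and geranyl bromide 11 and comes back at target 21. Isovanillin 1 would be protected (MOMCl, iPr2NEt, CH2Cl2) as 4-methoxy-3-(methoxymethoxy)benzaldehyde F1. Commercial 2,4,6-trihydroxyacetophenone would be C-geranylated with 11 (DBU, THF) to 1-[3-geranyl-2,4,6-trihydroxyphenyl]ethanone F2 and protected (NaH, MOMCl, DMF) as 1-[3-geranyl-2,4,6-tris(methoxymethoxy)phenyl]ethanone F3. Claisen–Schmidt condensation of F3 with F1 (KOH, EtOH) should give the tetrakis-MOM chalcone F4. Dilute HCl in MeOH should free the trihydroxychalcone F5, and NaOAc in EtOH at reflux should close it by oxa-Michael addition to racemic 6-geranyl-5,7,3'-trihydroxy-4'-methoxyflavanone F6. This fallback gives up the control of the main route: closure can use either ortho-hydroxyl and gives a racemate, so the regioisomers must be separated and the 2S enantiomer 21 obtained by chromatography on a chiral stationary phase.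

2. Step 3. The ester-deactivated dienol ether may add sluggishly to the electron-rich aldehyde, or the facial selectivity may be poor. The fallback sets the centre with a stoichiometric chiral reagent and builds the pyranone by a Claisen condensation; it sets out from aldehyde 2 and comes back at pyranone ester 6. Brown allylation of 2 with the B-allyldiisopinocampheylborane enantiomer that attacks the Si face (expected to be the (−)-reagent from (+)-α-pinene; Et2O, −78 °C, buffered H2O2 work-up) should give (1S)-1-[4-methoxy-3-(triisopropylsilyloxy)phenyl]but-3-en-1-ol F7. Wacker oxidation (PdCl2, CuCl, O2, DMF/H2O) should give (4S)-4-hydroxy-4-[4-methoxy-3-(triisopropylsilyloxy)phenyl]butan-2-one F8. Double deprotonation (LiN(iPr)2, 2.2 equiv, THF, −78 °C) and acylation at the methyl terminus with dimethyl oxalate should give methyl (6S)-6-hydroxy-6-[4-methoxy-3-(triisopropylsilyloxy)phenyl]-2,4-dioxohexanoate F9, which TFA in CH2Cl2 should cyclodehydrate to 6.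

3. Step 5. Diazomethane may add as a dipole to the doubly activated C5=C6 bond, or HCl may convert the diazo ketone into the chloromethyl ketone. The fallback installs the diazo group by diazo transfer instead of acylation; it sets out from acid chloride 9 and comes back at diazo ketone 10. Stille coupling of 9 with Me4Sn (cat. PhCH2Pd(PPh3)2Cl, THF, 60 °C) should give (2S)-6-acetyl-2-[4-methoxy-3-(triisopropylsilyloxy)phenyl]-2,3-dihydro-4H-pyran-4-one F10. Kinetic enolisation of the acetyl group (LiN(SiMe3)2, THF, −78 °C) and trifluoroacetylation (CF3CO2CH2CF3) should give (2S)-2-[4-methoxy-3-(triisopropylsilyloxy)phenyl]-6-(4,4,4-trifluoro-3-oxobutanoyl)-2,3-dihydro-4H-pyran-4-one F11, used crude. Detrifluoroacetylative diazo transfer (MsN3, Et3N, H2O, MeCN, rt) should then give 10.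

Further compounds
F1 | step 8 | 4-methoxy-3-(methoxymethoxy)benzaldehyde | COCOc1cc(C=O)ccc1OC
F2 | step 8 | 1-[3-geranyl-2,4,6-trihydroxyphenyl]ethanone | CC(=O)c1c(O)cc(O)c(C/C=C(\C)CCC=C(C)C)c1O
F3 | step 8 | 1-[3-geranyl-2,4,6-tris(methoxymethoxy)phenyl]ethanone | CC(=O)c1c(OCOC)cc(OCOC)c(C/C=C(\C)CCC=C(C)C)c1OCOC
F4 | step 8 | (2E)-1-[3-geranyl-2,4,6-tris(methoxymethoxy)phenyl]-3-[4-methoxy-3-(methoxymethoxy)phenyl]prop-2-en-1-one | COCOc1cc(/C=C/C(=O)c2c(OCOC)cc(OCOC)c(C/C=C(\C)CCC=C(C)C)c2OCOC)ccc1OC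
F5 | step 8 | (2E)-1-[3-geranyl-2,4,6-trihydroxyphenyl]-3-(3-hydroxy-4-methoxyphenyl)prop-2-en-1-one | COc1ccc(/C=C/C(=O)c2c(O)cc(O)c(C/C=C(\C)CCC=C(C)C)c2O)cc1O
F6 | step 8 | racemic 6-geranyl-5,7,3'-trihydroxy-4'-methoxyflavanone | COc1ccc(C2CC(=O)c3c(cc(O)c(C/C=C(\C)CCC=C(C)C)c3O)O2)cc1O
F7 | step 3 | (1S)-1-[4-methoxy-3-(triisopropylsilyloxy)phenyl]but-3-en-1-ol | COc1ccc([C@@H](O)CC=C)cc1O[Si](C(C)C)(C(C)C)C(C)C
F8 | step 3 | (4S)-4-hydroxy-4-[4-methoxy-3-(triisopropylsilyloxy)phenyl]butan-2-one | COc1ccc([C@@H](O)CC(C)=O)cc1O[Si](C(C)C)(C(C)C)C(C)C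
F9 | step 3 | methyl (6S)-6-hydroxy-6-[4-methoxy-3-(triisopropylsilyloxy)phenyl]-2,4-dioxohexanoate | COc1ccc([C@@H](O)CC(=O)CC(=O)C(=O)OC)cc1O[Si](C(C)C)(C(C)C)C(C)C
F10 | step 5 | (2S)-6-acetyl-2-[4-methoxy-3-(triisopropylsilyloxy)phenyl]-2,3-dihydro-4H-pyran-4-one | COc1ccc([C@@H]2CC(=O)C=C(O2)C(C)=O)cc1O[Si](C(C)C)(C(C)C)C(C)C
F11 | step 5 | (2S)-2-[4-methoxy-3-(triisopropylsilyloxy)phenyl]-6-(4,4,4-trifluoro-3-oxobutanoyl)-2,3-dihydro-4H-pyran-4-one | COc1ccc([C@@H]2CC(=O)C=C(O2)C(=O)CC(=O)C(F)(F)F)cc1O[Si](C(C)C)(C(C)C)C(C)C
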